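The over-reaction product appears to grow out of target, so I treat target as a decaying nuclide and follow its selectivity s, the share of target in all that became target or over-reaction product.

| setting | grey | blue | east | north |
|---|---|---|---|---|
| substrate | 0.14 M | 0.55 M | 0.40 M | 0.10 M |
| remark | run made earlier | run made earlier |  |  |
| time |  |  | 0.50 min | 2.0 min |

| run | time / s | target / % | over-reaction product / % | substrate / % |
|---|---|---|---|---|
| grey | 10.0 | 18.2 | 0.3 | 58.6 |
| grey | 15.0 | 21.0 | 0.5 | 47.1 |
| grey | 25.0 | 20.9 | 3.0 | 38.0 |
| grey | 40.0 | 23.6 | 4.6 | 32.0 |
| grey | 60.0 | 20.5 | 8.3 | 28.4 |
| grey | 80.0 | 19.9 | 10.0 | 25.5 |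
| blue | 12.0 | 44.1 | 4.5 | 30.1 |
| blue | 25.0 | 45.5 | 6.9 | 21.6 |
| blue | 40.0 | 43.5 | 13.0 | 18.2 |
| blue | 50.0 | 41.9 | 11.1 | 17.1 |
| blue | 60.0 | 37.8 | 16.9 | 16.8 |
| blue | 80.0 | 34.1 | 24.2 | 16.9 |

(each reading ± 1 percentage point)

- in percentages every species weighs as the substrate in it: one target or over-reaction product counts as two

- the flask that ends with the higher share of target in all that became target or over-reaction product, or "neither" when 2 percentage points or less lies between them (east / north / neither)
- share of target in all that became target or over-reaction product, east
- share of target in all that became target or over-reaction product, north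

In the first instants substrate pairs into target: blue holds 44.1% of target at 12.0 s, and grey holds 18.2% at 10.0 s. In the middle the substrate readings flatten, and the making of target sinks until it crosses the using up; the target readings, with their scatter, peak near 25.0 s in blue and near 40.0 s in grey.

Past that crossing the flask looks like a decay. Over-reaction product in blue rises from 4.5% to 24.2% between 12.0 s and 80.0 s, and dividing that rate by the mean target reading gives k_O = 0.00704 /s, the over-reaction constant. Grey, a quarter as concentrated, reads 0.00670 /s.

Concentration moves something else, the birth moment t_L: the instant at which a single burst of target would leave the observed share, s = exp(−k_O(t − t_L)). The last readings give t_L = 22.2 s in grey and 3.82 s in blue. I take t_L inversely proportional to the charge and average the two runs, which gives 6.51 s for east and 26.0 s for north. My reckoning then gives 84.8% for east and 51.6% for north.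

The forecast says east, with 84% (80% to 88%) and 55% (47% to 62%), on the ground that “Selectivity therefore depends mostly on time, not concentration”. My north lies 3.4 percentage points below its figure.

East ends at 85.2% and north at 53.2%, so east ends with the higher share, under this scheme:

    2 substrate ⇌ target (K = 13.0 /M, k = 0.120 /M/s)
    target → over-reaction product (k = 0.00670 /s)
    substrate ⇌ dormant form (K = 1.50, k = 0.0370 /s)

With each step taken net, east makes target 13.7 times faster than it uses it up at 0.0962 min, and that ratio is 0.524 at 0.500 min. Through k_O, east's share places the birth moment at 7.33 s. The same east flask read at 20 s then reckons to 91.5%, and it stands at 90.6%.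

All runs were generated by integration with constants of no real substance.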